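**Retrosynthetic overview**

1. The strategy rests on the C7–C8–C9–C10 segment of the 10-membered carbocycle. The acetate-bearing C8 is bonded on one side to C7 of the C7=C11 butenolide ring and on the other to the CH2 group C9, whose other neighbour is the methylene-bearing C10. The C8–O and C9–C10 bonds are therefore cut together, back to a C8=C9 vinyl group on the butenolide (a C9=C8–C7=C11 diene) and a C10 vinyl iodide.
2. The butenolide ring is cut at C7–C8, C11–C12 and O–C12 to a C6 propargylic alcohol, vinylmagnesium chloride and CO2.
3. The C6 carbinol comes from ligand-controlled alkynylation of a Z-enal with PMB propargyl ether. The C1 carbinol and the C10 vinyl metal come from TMS-acetylene addition to the C1–C6 aldehyde excised from neryl acetate, followed by ynone transfer hydrogenation and internal hydrostannation.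
4. Ring order: butenolide first, 10-membered carbocycle last by palladium-catalysed ring closure. The endgame exchanges the C13 PMB ether for acetate and frees the C1 hydroxyl.

Key step: step 13

Assumption: (S,S)-ProPhenol is taken to give the 6R carbinol in step 10 and RuCl(p-cymene)[(R,R)-TsDPEN] the 1R carbinol in step 5; each sense would be checked by Mosher ester analysis and the antipodal ligand used if needed.

Atom numbers C1–C15 are those of the target throughout.

**Route**

Step 1
Reactants: 1 neryl acetate
Product: 2 6,7-epoxyneryl acetate (racemic)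
Conditions: mCPBA, CH2Cl2, 0 °C
Reagents that add atoms: mCPBA (3-chloroperoxybenzoic acid), O=C(OO)c1cccc(Cl)c1
Why: Prilezhaev epoxidation should occur at the trisubstituted distal alkene because the other alkene is deactivated by the allylic acetate; the epoxide is racemic, which does not matter since both its carbons are cleaved in step 2.

Step 2
Reactants: 2 6,7-epoxyneryl acetate
Product: 4 (2Z)-3-methyl-6-oxohex-2-en-1-yl acetate, via 6,7-diol 3 (not isolated)
Conditions: H5IO6, THF/H2O, 0 °C to rt
Reagents that add atoms: water, O
Why: Aqueous periodic acid should hydrolyse the epoxide to glycol 3 and cleave it in the same flask (Malaprade glycol cleavage), releasing acetone and the aldehyde that becomes C1 while the Z-allylic acetate is untouched.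

Step 3
Reactants: 4 (2Z)-3-methyl-6-oxohex-2-en-1-yl acetate; 5 ethynyltrimethylsilane
Product: 7 racemic C1 propargylic alcohol (2Z)-6-hydroxy-3-methyl-8-(trimethylsilyl)oct-2-en-7-yn-1-yl acetate, via lithium (trimethylsilyl)acetylide 6 (not isolated)
Conditions: 5, n-BuLi, THF, −78 °C; then 4, −78 °C; aq. NH4Cl
Reagents that add atoms: none
Why: 1,2-Addition of a lithium acetylide to an aldehyde at −78 °C should be far faster than attack on the acetate ester, giving the C1 carbinol as a racemate whose configuration is fixed in steps 4 and 5.

Step 4
Reactants: 7 racemic C1 propargylic alcohol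
Product: 8 ynone (2Z)-3-methyl-6-oxo-8-(trimethylsilyl)oct-2-en-7-yn-1-yl acetate
Conditions: Dess–Martin periodinane, CH2Cl2, 0 °C to rt
Reagents that add atoms: none
Why: Dess–Martin oxidation should convert the secondary propargylic alcohol into the ynone under near-neutral conditions that leave the acetate, the C-silyl alkyne and the Z alkene alone.

Step 5
Reactants: 8 ynone
Product: 9 (1R)-propargylic alcohol (2Z,6R)-6-hydroxy-3-methyl-8-(trimethylsilyl)oct-2-en-7-yn-1-yl acetate
Conditions: RuCl(p-cymene)[(R,R)-TsDPEN] (2 mol %), KOH (2 mol %), i-PrOH, rt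
Reagents that add atoms: none
Why: Noyori asymmetric transfer hydrogenation of an alkynyl ketone, in which the ruthenium hydride and ligand N–H differentiate the alkynyl flank from the alkyl flank, should set C1 as R with the (R,R)-ligand.

Step 6
Reactants: 9 (1R)-propargylic alcohol
Product: 10 TBS ether of 9
Conditions: TBSCl, imidazole, DMF, rt
Reagents that add atoms: tert-butyldimethylsilyl chloride, CC(C)(C)[Si](C)(C)Cl
Why: Standard silylation of a secondary alcohol protects the C1 oxygen, which must not act as a nucleophile toward the allylpalladium in step 13.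

Step 7
Reactants: 10 TBS ether
Product: 11 (2Z,6R)-6-(tert-butyldimethylsilyloxy)-3-methyloct-2-en-7-yn-1-ol
Conditions: K2CO3, MeOH, rt
Reagents that add atoms: none
Why: Potassium carbonate in methanol should cleave the acetate by transesterification and the alkynyl C–Si bond by protodesilylation in one operation, while the secondary TBS ether is stable.

Step 8
Reactants: 11 terminal alkyne
Product: 12 (2Z,6R)-6-(tert-butyldimethylsilyloxy)-3-methyl-7-(tributylstannyl)octa-2,7-dien-1-ol
Conditions: Bu3SnH, Mo(CO)3(CNtBu)3 (5 mol %), hydroquinone (cat.), THF, 55 °C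
Reagents that add atoms: tributyltin hydride, CCCC[SnH](CCCC)CCCC
Why: Molybdenum-catalysed hydrostannation with this isonitrile complex is known to place tin on the internal carbon of terminal alkynes bearing a propargylic oxygen, giving the 1,1-disubstituted C10 vinylstannane; the trisubstituted alkene and free alcohol should not react.

Step 9
Reactants: 12 vinylstannane allylic alcohol
Product: 13 Z-enal (2Z,6R)-6-(tert-butyldimethylsilyloxy)-3-methyl-7-(tributylstannyl)octa-2,7-dienal
Conditions: MnO2, CH2Cl2, rt; filtered and used at once
Reagents that add atoms: none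
Why: MnO2 oxidises allylic alcohols selectively under neutral conditions, so the Z-enal should form without isomerisation if used directly, and the vinylstannane is inert to the oxidant.

Step 10
Reactants: 13 Z-enal; 14 4-methoxybenzyl propargyl ether
Product: 16 (1R,6R)-C6 propargylic alcohol, via methylzinc acetylide 15 (not isolated)
Conditions: 14, Me2Zn, (S,S)-ProPhenol (20 mol %), Ph3P=O (40 mol %), toluene, 0 °C; then 13
Reagents that add atoms: none
Why: Catalytic asymmetric alkynylation of an α,β-unsaturated aldehyde with the dinuclear zinc–ProPhenol catalyst: the ligand pocket dictates which aldehyde face the zinc acetylide attacks and should set C6 as R under reagent control, the remote C1 centre having little influence.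

Step 11
Reactants: 16 C6 propargylic alcohol; 17 vinylmagnesium chloride; 18 carbon dioxide
Product: 21 7-vinylbutenolide bearing the C10 tributylstannane, via vinylmagnesium chelate 19 (not isolated), via Z-hydroxy acid 20 (not isolated)
Conditions: 17 (excess), THF/cyclohexane, 65 °C; then CO2, −20 °C to rt; aq. citric acid
Reagents that add atoms: none
Why: Hydroxyl-directed anti-carbomagnesiation of a propargylic alcohol: the C6 magnesium alkoxide delivers vinyl to the proximal alkyne carbon C7 and leaves magnesium on C11 in a five-membered chelate, CO2 carboxylates the C11–Mg bond, and the acid, held cis to the C6 hydroxyl, lactonises on mild acidic work-up without the C6–O bond being broken.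

Step 12
Reactants: 21 7-vinylbutenolide stannane
Product: 22 7-vinylbutenolide bearing the C10 vinyl iodide
Conditions: I2, CH2Cl2, −78 to 0 °C; aq. Na2S2O3
Reagents that add atoms: iodine, II
Why: Iododestannylation is an ipso substitution at the vinyl C–Sn bond, the most nucleophilic site toward iodine at low temperature, and installs the C10 iodide with the alkene position unchanged.

Step 13
Reactants: 22 7-vinylbutenolide vinyl iodide
Product: 25 germacranolide core carrying 8-acetate 13-PMB ether 1-TBS ether, via vinylpalladium iodide 23 (not isolated), via allylpalladium acetate 24 (not isolated)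
Conditions: Pd(OAc)2 (20 mol %), AgOAc (2 equiv), DMF, 45 °C, 2 mM, slow addition of 22
Reagents that add atoms: silver acetate AgOAc, CC(=O)[O-].[Ag+]
Why: Proposed new method: oxidative addition of the C10–I bond to zerovalent palladium (generated in the flask from Pd(OAc)2) is followed by syn carbopalladation of the diene at its CH2 terminus C9, which forms the C9–C10 bond and an allylpalladium delocalised over C8–C7–C11; external acetate then substitutes at C8 and returns the metal to the zerovalent state while silver takes up iodide. The closest known reaction types are the intermolecular Heck-type 1,2-carbo-oxygenation of 1,3-dienes by aryl or vinyl halides with carboxylate capture, and macrocyclic Heck cyclisations; their combination as a ring closure has no precedent. The 10-membered carbocycle closes in the 10-endo-trig mode, since both C8 and C9 end up inside the ring. The new C8 stereocentre is controlled by the existing C6 centre: the short tether through C6 and the Z C4=C5 alkene should let the vinylpalladium reach only one diene face, and acetate entering anti to palladium is then expected, without modelling, to give 8S. The step needs attack at C8 and not C11, which the fully substituted C11 and retention of butenolide conjugation should secure. It also needs capture to outrun beta-hydride elimination and ionisation of the allylic C6–O bond, for which the strain of an endocyclic C8=C9 alkene, the phosphine-free catalyst, the moderate temperature and the capped C1 and C13 oxygens are relied on.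

Step 14
Reactants: 25 germacranolide core
Product: 26 13-alcohol (8-acetate, 1-TBS ether)
Conditions: DDQ, CH2Cl2/pH 7 buffer, 0 °C
Reagents that add atoms: none
Why: DDQ oxidises the electron-rich 4-methoxybenzyl ether by single-electron transfer to an oxocarbenium ion that water hydrolyses, freeing the C13 alcohol while silyl ether, acetate and lactone are untouched.

Step 15
Reactants: 26 13-alcohol
Product: 27 8,13-diacetate 1-TBS ether
Conditions: Ac2O, pyridine, DMAP (cat.), CH2Cl2, 0 °C to rt
Reagents that add atoms: acetic anhydride, CC(=O)OC(C)=O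
Why: DMAP-catalysed acylation of the unhindered primary allylic alcohol with acetic anhydride.

Step 16
Reactants: 27 8,13-diacetate 1-TBS ether
Product: 28 8alpha,13-diacetoxy-1beta-hydroxygermacra-4,7(11),10(14)-trien-6alpha,12-olide (target)
Conditions: HF·pyridine, pyridine/THF, 0 °C to rt
Reagents that add atoms: none
Why: Buffered HF–pyridine removes the secondary TBS ether by Si–F bond formation without the acetate migration or cleavage that basic fluoride sources could cause, and should give the target.

**Compound list**

1 | neryl acetate | CC(C)=CCC/C(C)=C\COC(C)=O | starting material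
2 | 6,7-epoxyneryl acetate (racemic) | CC1(C)OC1CC/C(C)=C\COC(C)=O | intermediate
3 | (2Z)-6,7-dihydroxy-3,7-dimethyloct-2-en-1-yl acetate (racemic diol, not isolated) | CC(C)(O)C(O)CC/C(C)=C\COC(C)=O | intermediate
4 | (2Z)-3-methyl-6-oxohex-2-en-1-yl acetate (C1–C6 and C15) | O=CCC/C(C)=C\COC(C)=O | intermediate
5 | ethynyltrimethylsilane (C10, C14) | C#C[Si](C)(C)C | starting material
6 | lithium (trimethylsilyl)acetylide (not isolated) | [Li]C#C[Si](C)(C)C | intermediate
7 | (2Z)-6-hydroxy-3-methyl-8-(trimethylsilyl)oct-2-en-7-yn-1-yl acetate, racemic at C1 | C[Si](C)(C)C#CC(O)CC/C(C)=C\COC(C)=O | intermediate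
8 | (2Z)-3-methyl-6-oxo-8-(trimethylsilyl)oct-2-en-7-yn-1-yl acetate (ynone) | C[Si](C)(C)C#CC(=O)CC/C(C)=C\COC(C)=O | intermediate
9 | (2Z,6R)-6-hydroxy-3-methyl-8-(trimethylsilyl)oct-2-en-7-yn-1-yl acetate (1R) | C[Si](C)(C)C#C[C@H](O)CC/C(C)=C\COC(C)=O | intermediate
10 | TBS ether of 9 | C[Si](C)(C)C#C[C@H](O[Si](C)(C)C(C)(C)C)CC/C(C)=C\COC(C)=O | intermediate
11 | (2Z,6R)-6-(tert-butyldimethylsilyloxy)-3-methyloct-2-en-7-yn-1-ol | C#C[C@H](O[Si](C)(C)C(C)(C)C)CC/C(C)=C\CO | intermediate
12 | (2Z,6R)-6-(tert-butyldimethylsilyloxy)-3-methyl-7-(tributylstannyl)octa-2,7-dien-1-ol | C=C([Sn](CCCC)(CCCC)CCCC)[C@H](O[Si](C)(C)C(C)(C)C)CC/C(C)=C\CO | intermediate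
13 | Z-enal with C1 TBS ether and C10 stannane | C=C([Sn](CCCC)(CCCC)CCCC)[C@H](O[Si](C)(C)C(C)(C)C)CC/C(C)=C\C=O | intermediate
14 | 4-methoxybenzyl propargyl ether (C7, C11, C13) | C#CCOCc1ccc(OC)cc1 | starting material
15 | methylzinc acetylide of 14 (not isolated) | C[Zn]C#CCOCc1ccc(OC)cc1 | intermediate
16 | (1R,6R)-C6 propargylic alcohol | C=C([Sn](CCCC)(CCCC)CCCC)[C@H](O[Si](C)(C)C(C)(C)C)CC/C(C)=C\[C@@H](O)C#CCOCc1ccc(OC)cc1 | intermediate
17 | vinylmagnesium chloride (C8, C9) | C=C[Mg]Cl | starting material
18 | carbon dioxide (C12) | O=C=O | starting material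
19 | five-membered oxamagnesacycle with vinyl on C7 and magnesium on C11 (not isolated) | C=CC1=C(COCc2ccc(OC)cc2)[Mg]O[C@@H]1/C=C(/C)CC[C@@H](O[Si](C)(C)C(C)(C)C)C(=C)[Sn](CCCC)(CCCC)CCCC | intermediate
20 | Z-hydroxy acid, C12 acid cis to the C6 hydroxyl (not isolated) | OC(=O)/C(COCc1ccc(OC)cc1)=C(/C=C)[C@H](O)/C=C(/C)CC[C@@H](O[Si](C)(C)C(C)(C)C)C(=C)[Sn](CCCC)(CCCC)CCCC | intermediate
21 | 7-vinylbutenolide with C10 tributylstannane (1R,6R) | C=CC1=C(COCc2ccc(OC)cc2)C(=O)O[C@@H]1/C=C(/C)CC[C@@H](O[Si](C)(C)C(C)(C)C)C(=C)[Sn](CCCC)(CCCC)CCCC | intermediate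
22 | 7-vinylbutenolide with C10 vinyl iodide (1R,6R) | C=CC1=C(COCc2ccc(OC)cc2)C(=O)O[C@@H]1/C=C(/C)CC[C@@H](O[Si](C)(C)C(C)(C)C)C(I)=C | intermediate
23 | C10 vinylpalladium iodide (not isolated) | C=CC1=C(COCc2ccc(OC)cc2)C(=O)O[C@@H]1/C=C(/C)CC[C@@H](O[Si](C)(C)C(C)(C)C)C(=C)[Pd]I | intermediate
24 | macrocyclic allylpalladium acetate, drawn in its C8-bonded form with palladium anti to the incoming acetate (not isolated) | C=C1C[C@@H]([Pd]OC(C)=O)C2=C(COCc3ccc(OC)cc3)C(=O)O[C@@H]2/C=C(/C)CC[C@H]1O[Si](C)(C)C(C)(C)C | intermediate
25 | germacranolide core, 8-acetate, 13-PMB ether, 1-TBS ether (1R,6R,8S) | C=C1C[C@H](OC(C)=O)C2=C(COCc3ccc(OC)cc3)C(=O)O[C@@H]2/C=C(/C)CC[C@H]1O[Si](C)(C)C(C)(C)C | intermediate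
26 | 13-alcohol, 8-acetate, 1-TBS ether | C=C1C[C@H](OC(C)=O)C2=C(CO)C(=O)O[C@@H]2/C=C(/C)CC[C@H]1O[Si](C)(C)C(C)(C)C | intermediate
27 | 8,13-diacetate 1-TBS ether | C=C1C[C@H](OC(C)=O)C2=C(COC(C)=O)C(=O)O[C@@H]2/C=C(/C)CC[C@H]1O[Si](C)(C)C(C)(C)C | intermediate
28 | 8alpha,13-diacetoxy-1beta-hydroxygermacra-4,7(11),10(14)-trien-6alpha,12-olide | C=C1C[C@H](OC(C)=O)C2=C(COC(C)=O)C(=O)O[C@@H]2/C=C(/C)CC[C@H]1O | target

**Step count and risks**

Total step count: 16. Longest linear sequence: 16 steps (1 to 28).

Steps most likely to fail:

1. Step 13 (the one step put forward as a new method). Beta-hydride elimination from the allylpalladium may outrun acetate capture. Zerovalent palladium may ionise the allylic C6–O lactone bond or the product acetate. Oligomerisation may compete with ring closure, and acetate may be delivered to the wrong face of C8.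
 Fallback (known chemistry, ring closed at C8–C9 by chromium-mediated carbonyl allylation instead of at C9–C10): it sets out from vinyl iodide 22. Lemieux–Johnson oxidation (OsO4 cat., NaIO4, 2,6-lutidine, dioxane/H2O) would cut the terminal C8=C9 alkene, the only unhindered monosubstituted one, to the 7-formylbutenolide F1. Site selectivity over the Z-trisubstituted C4=C5 alkene, which carries the allylic lactone oxygen, is the point to verify. Stille coupling of the C10 iodide with (tributylstannyl)methanol (Pd2(dba)3, tri(2-furyl)phosphine, NMP, 50 °C) would give the 2-substituted allylic alcohol F2, now carrying C9. Mesylation and LiBr displacement would give the allylic bromide F3. Nozaki–Hiyama allylation with CrCl2 in THF at high dilution should close the 10-membered ring to the homoallylic alcohol F4, with C8 set under substrate control in the chair-like allylchromium transition state. Acetylation (Ac2O, pyridine, DMAP) brings the route back at 25.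

2. Step 11. The C11–magnesium intermediate may expel the C13 4-methoxybenzyl oxide by beta-elimination, giving a vinylallene. Carbometalation may also be too slow at a temperature the substrate tolerates, and the stannane may be lost by protonolysis on acidic work-up.
 Fallback (syn-carbocupration of an alkynoate instead of anti-carbomagnesiation of the alkynol): it sets out from enal 13. The same zinc–ProPhenol alkynylation with methyl propiolate would give the gamma-hydroxy ynoate F5, which already holds C12. Lithium divinylcuprate (CH2=CH)2CuLi in THF at −78 °C should add vinyl to C7 in the syn sense. The resulting alpha-cuprio enoate would be alkylated at C11 with 4-methoxybenzyl chloromethyl ether, so no carbon–metal bond beta to the C13 oxygen is ever formed. The Z-hydroxy ester lactonises on work-up and the route is rejoined at 21.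

3. Step 10. Facial selectivity may be poor with the Z-configured beta,beta-disubstituted enal, the enal may isomerise from Z to E before addition, and turnover may be slow with the hindered substrate.
 Fallback (non-selective addition, then reagent-controlled reduction): it sets out from enal 13. Ether 14 is deprotonated with n-BuLi and added at −78 °C without facial control, giving 16 together with its C6 epimer F6. MnO2 would oxidise the mixture to the alkenyl alkynyl ketone F7. Corey–Bakshi–Shibata reduction ((R)-2-methyl-CBS-oxazaborolidine, catecholborane, toluene, −78 °C), with the alkynyl group acting as the small substituent, should return the 6R alcohol, and the route is rejoined at 16.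

**Further compounds**

F1 | step 13 | 7-formylbutenolide with C10 vinyl iodide | O=CC1=C(COCc2ccc(OC)cc2)C(=O)O[C@@H]1/C=C(/C)CC[C@@H](O[Si](C)(C)C(C)(C)C)C(I)=C
F2 | step 13 | 7-formylbutenolide with C10 2-(hydroxymethyl)vinyl unit (C9 alcohol) | O=CC1=C(COCc2ccc(OC)cc2)C(=O)O[C@@H]1/C=C(/C)CC[C@@H](O[Si](C)(C)C(C)(C)C)C(=C)CO
F3 | step 13 | 7-formylbutenolide with C9 allylic bromide | O=CC1=C(COCc2ccc(OC)cc2)C(=O)O[C@@H]1/C=C(/C)CC[C@@H](O[Si](C)(C)C(C)(C)C)C(=C)CBr
F4 | step 13 | 8-hydroxy macrocycle, 13-PMB ether, 1-TBS ether (8S) | C=C1C[C@H](O)C2=C(COCc3ccc(OC)cc3)C(=O)O[C@@H]2/C=C(/C)CC[C@H]1O[Si](C)(C)C(C)(C)C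
F5 | step 11 | methyl gamma-hydroxy ynoate (6R) with C10 stannane | C=C([Sn](CCCC)(CCCC)CCCC)[C@H](O[Si](C)(C)C(C)(C)C)CC/C(C)=C\[C@@H](O)C#CC(=O)OC
F6 | step 10 | C6 epimer of 16 (6S) | C=C([Sn](CCCC)(CCCC)CCCC)[C@H](O[Si](C)(C)C(C)(C)C)CC/C(C)=C\[C@H](O)C#CCOCc1ccc(OC)cc1
F7 | step 10 | C6 alkenyl alkynyl ketone | C=C([Sn](CCCC)(CCCC)CCCC)[C@H](O[Si](C)(C)C(C)(C)C)CC/C(C)=C\C(=O)C#CCOCc1ccc(OC)cc1
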